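**Retrosynthetic overview** (germacrane numbering)
1. The ten-membered carbocycle (C1–C10) is formed last, by Nozaki–Hiyama–Kishi closure of C1–C10 (C10 alkenyl iodide + C1 aldehyde); C1 is then fixed by oxidation and CBS reduction.
2. The α-methylene-γ-lactone (O6–C12–C11–C7–C6) is formed first, by making C11–C7: a PMe3-triggered intramolecular Morita–Baylis–Hillman alkylation in which an acrylate on O6 opens the C7–C8 epoxide (5-exo). It sets C7, frees O8 for the (S)-2-methylbutanoate and leaves the C11=C13 methylene.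
3. Enabling feature: C6 (lactone O), C7 (bearing C11) and C8 (O-acyl) are contiguous, O6 is one atom away from C7, and the C7–C11 and C8–O bonds are anti. C6–C7–C8 is therefore the imprint of anti opening at C7 of an erythro trans-2,3-epoxy alcohol by the α-carbon of its own O6 ester.
4. Epoxy alcohol ⇐ Sharpless epoxidation of a (6S,7E)-dienol ⇐ asymmetric alkenylzinc addition of a C7–C10 dienyl unit to a C1–C6 enal.
5. Both ring-cis trisubstituted alkenes come from hydroxyl-directed trans-hydroalumination/iodination of butynols; the C4 iodide is alkylated (B-alkyl Suzuki–Miyaura), the C10 iodide is kept as the ring-closing handle.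

Key step: step 11

Remark on numbering: ring carbons C1–C10; C11, C12, C13 = lactone α-carbon, carbonyl carbon, exocyclic CH2; C14 = CH3 on C10; C15 = CH2OH on C4. Fragments keep these numbers.
Assumption: (−)-MIB is taken to direct the alkenylzinc to the Si face of enal 7, by analogy with its behaviour towards other aldehydes; if the sense were opposite, (+)-MIB would be used, and step 9 removes the minor enantiomer in either case.

Step 1
Reactants: 1 but-2-yne-1,4-diol
Product: 2 4-[(tert-butyldimethylsilyl)oxy]but-2-yn-1-ol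
Conditions: NaH (1.0 equiv), THF, 0 °C; TBSCl (1.0 equiv), 0 °C → rt
Reagents that add atoms: tert-butyldimethylsilyl chloride (TBSCl), CC(C)(C)[Si](C)(C)Cl
Why: Monosilylation of a symmetrical diol through its sparingly soluble monosodium alkoxide should stop after one silyl ether is formed, leaving the second hydroxyl for the directed reduction; no stereocentre is formed.

Step 2
Reactants: 2 4-[(tert-butyldimethylsilyl)oxy]but-2-yn-1-ol
Product: 3 (Z)-4-[(tert-butyldimethylsilyl)oxy]-3-iodobut-2-en-1-ol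
Conditions: NaAlH2(OCH2CH2OCH3)2 (Red-Al), THF, 0 °C; then I2, −78 → 0 °C
Reagents that add atoms: iodine, II
Why: Hydroxyl-directed trans-hydroalumination of the propargylic alcohol places aluminium on the distal alkyne carbon (C4) in a five-membered alkoxyaluminate, and iodinolysis with retention should give the alkenyl iodide with iodine cis to CH2OH (C6), which fixes the ring-cis C4=C5 geometry.

Step 3
Reactants: 3 (Z)-4-[(tert-butyldimethylsilyl)oxy]-3-iodobut-2-en-1-ol; 4 3,3-dimethoxyprop-1-ene
Product: 6 (E)-3-{[(tert-butyldimethylsilyl)oxy]methyl}-6,6-dimethoxyhex-2-en-1-ol, via alkylborane 5 (not isolated)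
Conditions: 4, 9-BBN, THF, 0 °C → rt; then 3, PdCl2(dppf) (5 mol%), AsPh3, Cs2CO3, DMF/H2O, rt
Reagents that add atoms: none
Why: Anti-Markovnikov hydroboration followed by B-alkyl Suzuki–Miyaura coupling, which proceeds with retention at the alkenyl iodide and tolerates the free allylic alcohol, should attach C3–C1 (C1 masked as the dimethyl acetal) cis to C6.

Step 4
Reactants: 6 (E)-3-{[(tert-butyldimethylsilyl)oxy]methyl}-6,6-dimethoxyhex-2-en-1-ol
Product: 7 (E)-3-{[(tert-butyldimethylsilyl)oxy]methyl}-6,6-dimethoxyhex-2-enal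
Conditions: MnO2, CH2Cl2, rt
Reagents that add atoms: none
Why: MnO2 oxidation of the primary allylic alcohol should give the β,β-disubstituted enal without touching the acetal or silyl ether and without scrambling the alkene geometry.

Step 5
Reactants: 8 but-2-yn-1-ol
Product: 9 (Z)-3-iodobut-2-en-1-ol
Conditions: NaAlH2(OCH2CH2OCH3)2 (Red-Al), THF, 0 °C; then I2, −78 → 0 °C
Reagents that add atoms: iodine, II
Why: The same directed trans-hydroalumination/iodinolysis should place iodine on C10 cis to the carbinol carbon (future C8), which fixes the ring-cis C9=C10 geometry.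

Step 6
Reactants: 9 (Z)-3-iodobut-2-en-1-ol
Product: 10 (Z)-3-iodobut-2-enal
Conditions: MnO2, CH2Cl2, rt
Reagents that add atoms: none
Why: MnO2 oxidation of the allylic alcohol under neutral conditions should give the β-iodo enal with the Z geometry intact.

Step 7
Reactants: 10 (Z)-3-iodobut-2-enal; 11 (trimethylsilyl)diazomethane
Product: 12 (Z)-4-iodopent-3-en-1-yne
Conditions: 11, LiN(i-Pr)2, THF, −78 °C; then 10, −78 °C → rt
Reagents that add atoms: none
Why: Colvin alkyne homologation (1,2-addition of the lithiated silyldiazomethane, loss of silanolate and N2, 1,2-hydrogen shift) should turn the aldehyde into the terminal alkyne that supplies C7, at a temperature at which the Z-alkenyl iodide is not touched.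

Step 8
Reactants: 12 (Z)-4-iodopent-3-en-1-yne; 7 (E)-3-{[(tert-butyldimethylsilyl)oxy]methyl}-6,6-dimethoxyhex-2-enal
Product: 15 (4E,6S,7E,9Z)-4-{[(tert-butyldimethylsilyl)oxy]methyl}-10-iodo-1,1-dimethoxyundeca-4,7,9-trien-6-ol, via dienylborane 13 (not isolated), via dienylzinc 14 (not isolated)
Conditions: 12, Cy2BH, toluene, 0 °C → rt; Me2Zn, −78 °C; (−)-MIB (5 mol%); then 7, −20 → 0 °C; aqueous work-up
Reagents that add atoms: none
Why: Syn hydroboration of the terminal alkyne sets the E C7=C8 alkene, boron-to-zinc exchange gives the dienylzinc, and the amino-alcohol-catalysed asymmetric alkenylzinc addition to the aldehyde should deliver the dienyl group to the Si face and set C6 as S.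

Step 9
Reactants: 15 (4E,6S,7E,9Z)-4-{[(tert-butyldimethylsilyl)oxy]methyl}-10-iodo-1,1-dimethoxyundeca-4,7,9-trien-6-ol
Product: 16 (1R,2E)-3-{[(tert-butyldimethylsilyl)oxy]methyl}-1-{(2R,3R)-3-[(Z)-2-iodoprop-1-en-1-yl]oxiran-2-yl}-6,6-dimethoxyhex-2-en-1-ol
Conditions: Ti(OiPr)4 (0.3 equiv), D-(−)-diisopropyl tartrate (0.36 equiv), t-BuOOH (1.0 equiv), 4 Å MS, CH2Cl2, −20 °C
Reagents that add atoms: tert-butyl hydroperoxide, CC(C)(C)OO
Why: Sharpless asymmetric epoxidation with D-(−)-tartrate is matched for the 6S alcohol and should epoxidise only the E-disubstituted C7=C8 alkene to the erythro epoxy alcohol, the tartrate setting C7 and C8, while the cis-substituted C4=C5 alkene and any 6R alcohol react far more slowly.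

Step 10
Reactants: 16 (1R,2E)-3-{[(tert-butyldimethylsilyl)oxy]methyl}-1-{(2R,3R)-3-[(Z)-2-iodoprop-1-en-1-yl]oxiran-2-yl}-6,6-dimethoxyhex-2-en-1-ol; 17 acryloyl chloride
Product: 18 (1R,2E)-3-{[(tert-butyldimethylsilyl)oxy]methyl}-1-{(2S,3R)-3-[(Z)-2-iodoprop-1-en-1-yl]oxiran-2-yl}-6,6-dimethoxyhex-2-en-1-yl prop-2-enoate
Conditions: i-Pr2NEt, CH2Cl2, −40 → 0 °C
Reagents that add atoms: none
Why: O-acylation of the secondary alcohol with an acid chloride and a hindered amine base at low temperature should give the acrylate without opening the epoxide and without change at C6 (the descriptor at the epoxide carbon changes only because of CIP priorities).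

Step 11
Reactants: 18 (1R,2E)-3-{[(tert-butyldimethylsilyl)oxy]methyl}-1-{(2S,3R)-3-[(Z)-2-iodoprop-1-en-1-yl]oxiran-2-yl}-6,6-dimethoxyhex-2-en-1-yl prop-2-enoate
Product: 21 (4R,5R)-5-[(E)-2-{[(tert-butyldimethylsilyl)oxy]methyl}-5,5-dimethoxypent-1-en-1-yl]-4-[(1S,2Z)-1-hydroxy-3-iodobut-2-en-1-yl]-3-methylideneoxolan-2-one, via phosphonium enolate 19 (not isolated), via phosphonium alkoxide 20 (not isolated)
Conditions: PMe3 (0.5 equiv), t-BuOH/THF (1:1, 0.02 M), rt, argon
Reagents that add atoms: none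
Why: Proposed new method: PMe3 adds reversibly to the acrylate β-carbon (C13) to give phosphonium enolate 19, whose α-carbon (C11) attacks epoxide carbon C7 from the side opposite the C7–O bond; the liberated C8 alkoxide (20) then removes the C11 proton and PMe3 is expelled by E1cB elimination, which regenerates the phosphine and leaves the C11=C13 methylene, the closest known reaction type being the phosphine-mediated intramolecular Morita–Baylis–Hillman alkylation of enones by tethered epoxides or alkyl halides, extended here to an acrylate ester tethered through its ester oxygen. The γ-lactone ring (O6–C12–C11–C7–C6) closes in the 5-exo-tet mode, the mode in which carbamate, carbonate and stabilised-carbanion nucleophiles tethered to the oxygen of 2,3-epoxy alcohols open the epoxide at C2. C7 is set by SN2 inversion, so its configuration is dictated by the tartrate-derived epoxide, while C8 keeps its C–O bond and C6 is untouched; the trans relation of the C5 and C8 substituents on the lactone follows from the erythro trans-epoxy ester. The step needs attack at C7 rather than at the allylic carbon C8 (6-endo) and phosphine addition to the acrylate only: the first is secured by the three-atom tether and the collinear exo trajectory under Lewis-acid-free conditions, the second by the much higher Michael reactivity of the unsubstituted acrylate compared with the alkenyl iodide and the epoxide. Because the only base is the internal alkoxide in t-BuOH, the acetal, the silyl ether and the C1 oxidation level (kept as acetal so that no aldehyde competes) should survive.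

Step 12
Reactants: 21 (4R,5R)-5-[(E)-2-{[(tert-butyldimethylsilyl)oxy]methyl}-5,5-dimethoxypent-1-en-1-yl]-4-[(1S,2Z)-1-hydroxy-3-iodobut-2-en-1-yl]-3-methylideneoxolan-2-one; 22 (S)-2-methylbutanoic acid
Product: 23 (1S,2Z)-1-{(2R,3S)-2-[(E)-2-{[(tert-butyldimethylsilyl)oxy]methyl}-5,5-dimethoxypent-1-en-1-yl]-4-methylidene-5-oxooxolan-3-yl}-3-iodobut-2-en-1-yl (2S)-2-methylbutanoate
Conditions: DIC, DMAP (0.1 equiv), CH2Cl2, 0 °C → rt
Reagents that add atoms: none
Why: Steglich esterification of the only free hydroxyl (C8) with catalytic DMAP at low temperature should install the side chain with retention at C8 and without epimerising the α-stereocentre of the acid.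

Step 13
Reactants: 23 (1S,2Z)-1-{(2R,3S)-2-[(E)-2-{[(tert-butyldimethylsilyl)oxy]methyl}-5,5-dimethoxypent-1-en-1-yl]-4-methylidene-5-oxooxolan-3-yl}-3-iodobut-2-en-1-yl (2S)-2-methylbutanoate
Product: 24 (1S,2Z)-1-{(2R,3S)-2-[(E)-2-{[(tert-butyldimethylsilyl)oxy]methyl}-5-oxopent-1-en-1-yl]-4-methylidene-5-oxooxolan-3-yl}-3-iodobut-2-en-1-yl (2S)-2-methylbutanoate
Conditions: PPTS (0.2 equiv), acetone/H2O (9:1), 40 °C
Reagents that add atoms: water, O
Why: Mild acid-catalysed hydrolysis of the aliphatic dimethyl acetal should release the C1 aldehyde while the primary silyl ether, the allylic ester and the α-methylene lactone persist.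

Step 14
Reactants: 24 (1S,2Z)-1-{(2R,3S)-2-[(E)-2-{[(tert-butyldimethylsilyl)oxy]methyl}-5-oxopent-1-en-1-yl]-4-methylidene-5-oxooxolan-3-yl}-3-iodobut-2-en-1-yl (2S)-2-methylbutanoate
Product: 25 (1RS,4E,6R,7R,8R,9Z)-15-[(tert-butyldimethylsilyl)oxy]-1-hydroxy-8-[(2S)-2-methylbutanoyloxy]germacra-4,9,11(13)-trien-12,6-olide (C1 epimer mixture)
Conditions: CrCl2 (8 equiv), NiCl2 (0.1 equiv), degassed DMSO/THF, rt, slow addition to 2 mM
Reagents that add atoms: none
Why: Intramolecular Nozaki–Hiyama–Kishi coupling, in which the C10 alkenylchromium forms with retention of geometry and adds chemoselectively to the C1 aldehyde at high dilution, should close the ten-membered ring with both trisubstituted alkenes ring-cis, the lactone and esters being inert to divalent chromium; the new C1 carbinol is expected as an epimer mixture that steps 15 and 16 converge.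

Step 15
Reactants: 25 (1RS,4E,6R,7R,8R,9Z)-15-[(tert-butyldimethylsilyl)oxy]-1-hydroxy-8-[(2S)-2-methylbutanoyloxy]germacra-4,9,11(13)-trien-12,6-olide
Product: 26 (4E,6R,7R,8R,9Z)-15-[(tert-butyldimethylsilyl)oxy]-8-[(2S)-2-methylbutanoyloxy]-1-oxogermacra-4,9,11(13)-trien-12,6-olide
Conditions: Dess–Martin periodinane, CH2Cl2, 0 °C → rt
Reagents that add atoms: none
Why: Dess–Martin oxidation of the only free (allylic) alcohol should converge both C1 epimers to one Z-enone under conditions that neither epimerise C7 nor eliminate the C8 ester.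

Step 16
Reactants: 26 (4E,6R,7R,8R,9Z)-15-[(tert-butyldimethylsilyl)oxy]-8-[(2S)-2-methylbutanoyloxy]-1-oxogermacra-4,9,11(13)-trien-12,6-olide
Product: 27 (1S,4E,6R,7R,8R,9Z)-15-[(tert-butyldimethylsilyl)oxy]-1-hydroxy-8-[(2S)-2-methylbutanoyloxy]germacra-4,9,11(13)-trien-12,6-olide
Conditions: (R)-2-methyl-CBS-oxazaborolidine (0.5 equiv), catecholborane (2 equiv), toluene, −78 °C
Reagents that add atoms: none
Why: Corey–Bakshi–Shibata reduction with the trisubstituted alkenyl carbon C10 as the large and the C2 methylene as the small ketone substituent should deliver hydride under reagent control to give the 1S allylic alcohol, catecholborane at −78 °C leaving the lactone, the ester and the α-methylene group untouched.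

Step 17
Reactants: 27 (1S,4E,6R,7R,8R,9Z)-15-[(tert-butyldimethylsilyl)oxy]-1-hydroxy-8-[(2S)-2-methylbutanoyloxy]germacra-4,9,11(13)-trien-12,6-olide
Product: 28 (1S,4E,6R,7R,8R,9Z)-1,15-dihydroxy-8-[(2S)-2-methylbutanoyloxy]germacra-4,9,11(13)-trien-12,6-olide (target CNP0526758.1)
Conditions: HF·pyridine, pyridine, THF, 0 °C
Reagents that add atoms: none
Why: Buffered fluoride cleavage of the primary silyl ether should free the C15 alcohol without acyl migration or conjugate addition to the α-methylene lactone.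

**Compound list**
1 | but-2-yne-1,4-diol | OCC#CCO | starting material
2 | 4-[(tert-butyldimethylsilyl)oxy]but-2-yn-1-ol | CC(C)(C)[Si](C)(C)OCC#CCO | intermediate
3 | (Z)-4-[(tert-butyldimethylsilyl)oxy]-3-iodobut-2-en-1-ol | OC/C=C(I)/CO[Si](C)(C)C(C)(C)C | intermediate
4 | 3,3-dimethoxyprop-1-ene (acrolein dimethyl acetal) | C=CC(OC)OC | starting material
5 | 9-(3,3-dimethoxypropyl)-9-borabicyclo[3.3.1]nonane | COC(OC)CCB1C2CCCC1CCC2 | intermediate (not isolated)
6 | (E)-3-{[(tert-butyldimethylsilyl)oxy]methyl}-6,6-dimethoxyhex-2-en-1-ol | OC/C=C(CCC(OC)OC)/CO[Si](C)(C)C(C)(C)C | intermediate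
7 | (E)-3-{[(tert-butyldimethylsilyl)oxy]methyl}-6,6-dimethoxyhex-2-enal | O=C/C=C(CCC(OC)OC)/CO[Si](C)(C)C(C)(C)C | intermediate
8 | but-2-yn-1-ol | CC#CCO | starting material
9 | (Z)-3-iodobut-2-en-1-ol | C/C(I)=C/CO | intermediate
10 | (Z)-3-iodobut-2-enal | C/C(I)=C/C=O | intermediate
11 | (trimethylsilyl)diazomethane | C[Si](C)(C)C=[N+]=[N-] | starting material
12 | (Z)-4-iodopent-3-en-1-yne | C/C(I)=C/C#C | intermediate
13 | dicyclohexyl[(1E,3Z)-4-iodopenta-1,3-dien-1-yl]borane | C/C(I)=C/C=C/B(C1CCCCC1)C1CCCCC1 | intermediate (not isolated)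
14 | [(1E,3Z)-4-iodopenta-1,3-dien-1-yl](methyl)zinc | C/C(I)=C/C=C/[Zn]C | intermediate (not isolated)
15 | (4E,6S,7E,9Z)-4-{[(tert-butyldimethylsilyl)oxy]methyl}-10-iodo-1,1-dimethoxyundeca-4,7,9-trien-6-ol | COC(OC)CC/C(CO[Si](C)(C)C(C)(C)C)=C\[C@@H](O)/C=C/C=C(/C)I | intermediate
16 | (1R,2E)-3-{[(tert-butyldimethylsilyl)oxy]methyl}-1-{(2R,3R)-3-[(Z)-2-iodoprop-1-en-1-yl]oxiran-2-yl}-6,6-dimethoxyhex-2-en-1-ol | COC(OC)CC/C(CO[Si](C)(C)C(C)(C)C)=C\[C@@H](O)[C@H]1O[C@@H]1/C=C(/C)I | intermediate
17 | acryloyl chloride | C=CC(=O)Cl | starting material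
18 | (1R,2E)-3-{[(tert-butyldimethylsilyl)oxy]methyl}-1-{(2S,3R)-3-[(Z)-2-iodoprop-1-en-1-yl]oxiran-2-yl}-6,6-dimethoxyhex-2-en-1-yl prop-2-enoate | COC(OC)CC/C(CO[Si](C)(C)C(C)(C)C)=C\[C@@H](OC(=O)C=C)[C@H]1O[C@@H]1/C=C(/C)I | intermediate
19 | phosphonium enolate zwitterion (PMe3 added to C13 of 18; enolate at C11/C12) | COC(OC)CC/C(CO[Si](C)(C)C(C)(C)C)=C\[C@@H](OC([O-])=CC[P+](C)(C)C)[C@H]1O[C@@H]1/C=C(/C)I | intermediate (not isolated)
20 | γ-lactone phosphonium alkoxide zwitterion (C11–C7 bond formed; CH2PMe3+ on C11; alkoxide on C8) | C[P+](C)(C)CC1C(=O)O[C@H](/C=C(/CO[Si](C)(C)C(C)(C)C)CCC(OC)OC)[C@H]1[C@H]([O-])/C=C(/C)I | intermediate (not isolated)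
21 | (4R,5R)-5-[(E)-2-{[(tert-butyldimethylsilyl)oxy]methyl}-5,5-dimethoxypent-1-en-1-yl]-4-[(1S,2Z)-1-hydroxy-3-iodobut-2-en-1-yl]-3-methylideneoxolan-2-one | C=C1C(=O)O[C@H](/C=C(/CO[Si](C)(C)C(C)(C)C)CCC(OC)OC)[C@H]1[C@H](O)/C=C(/C)I | intermediate
22 | (S)-2-methylbutanoic acid | CC[C@H](C)C(=O)O | starting material
23 | (1S,2Z)-1-{(2R,3S)-2-[(E)-2-{[(tert-butyldimethylsilyl)oxy]methyl}-5,5-dimethoxypent-1-en-1-yl]-4-methylidene-5-oxooxolan-3-yl}-3-iodobut-2-en-1-yl (2S)-2-methylbutanoate | C=C1C(=O)O[C@H](/C=C(/CO[Si](C)(C)C(C)(C)C)CCC(OC)OC)[C@H]1[C@H](OC(=O)[C@@H](C)CC)/C=C(/C)I | intermediate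
24 | (1S,2Z)-1-{(2R,3S)-2-[(E)-2-{[(tert-butyldimethylsilyl)oxy]methyl}-5-oxopent-1-en-1-yl]-4-methylidene-5-oxooxolan-3-yl}-3-iodobut-2-en-1-yl (2S)-2-methylbutanoate | C=C1C(=O)O[C@H](/C=C(/CO[Si](C)(C)C(C)(C)C)CCC=O)[C@H]1[C@H](OC(=O)[C@@H](C)CC)/C=C(/C)I | intermediate
25 | (1RS,4E,6R,7R,8R,9Z)-15-[(tert-butyldimethylsilyl)oxy]-1-hydroxy-8-[(2S)-2-methylbutanoyloxy]germacra-4,9,11(13)-trien-12,6-olide (C1 epimer mixture) | C=C1C(=O)O[C@@H]2/C=C(/CO[Si](C)(C)C(C)(C)C)CCC(O)/C(C)=C\[C@@H](OC(=O)[C@@H](C)CC)[C@@H]12 | intermediate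
26 | (4E,6R,7R,8R,9Z)-15-[(tert-butyldimethylsilyl)oxy]-8-[(2S)-2-methylbutanoyloxy]-1-oxogermacra-4,9,11(13)-trien-12,6-olide | C=C1C(=O)O[C@@H]2/C=C(/CO[Si](C)(C)C(C)(C)C)CCC(=O)/C(C)=C\[C@@H](OC(=O)[C@@H](C)CC)[C@@H]12 | intermediate
27 | (1S,4E,6R,7R,8R,9Z)-15-[(tert-butyldimethylsilyl)oxy]-1-hydroxy-8-[(2S)-2-methylbutanoyloxy]germacra-4,9,11(13)-trien-12,6-olide | C=C1C(=O)O[C@@H]2/C=C(/CO[Si](C)(C)C(C)(C)C)CC[C@H](O)/C(C)=C\[C@@H](OC(=O)[C@@H](C)CC)[C@@H]12 | intermediate
28 | (1S,4E,6R,7R,8R,9Z)-1,15-dihydroxy-8-[(2S)-2-methylbutanoyloxy]germacra-4,9,11(13)-trien-12,6-olide (CNP0526758.1) | C=C1C(=O)O[C@@H]2/C=C(/CO)CC[C@H](O)/C(C)=C\[C@@H](OC(=O)[C@@H](C)CC)[C@@H]12 | target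

**Totals and risks**
Total step count: 17. Longest linear sequence: 14 steps (1 → 2 → 3 → 6 → 7 → 15 → 16 → 18 → 21 → 23 → 24 → 25 → 26 → 27 → 28).

Step 11 (bears the label). What may go wrong: the phosphonium enolate is protonated or consumed by intermolecular Rauhut–Currier-type oligomerisation, or the phosphine attacks the vinyl epoxide, faster than the 5-exo alkylation. Fallback with known chemistry, setting out from 16 and coming back at 21: 16 is esterified with diethylphosphonoacetic acid (DIC, cat. DMAP, CH2Cl2) to the diethylphosphonoacetate F1. Deprotonation (NaH, THF, 0 °C → rt) should trigger 5-exo opening of the epoxide at C7 by the phosphonate-stabilised carbanion, again with inversion, to give the α-(diethoxyphosphoryl)-γ-lactone F2 with the free C8 hydroxyl. Horner–Wadsworth–Emmons methylenation of F2 (aqueous formaldehyde, K2CO3, THF, rt) then installs the C11=C13 methylene and gives 21.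

Step 14. What may go wrong: intermolecular coupling and protodeiodination outcompete ring closure because the rigid trans-fused lactone holds the C1 aldehyde and the C10 alkenylchromium apart. Fallback, setting out from 18 and coming back at 25: the carbocycle is closed before the lactone. Acetal hydrolysis of 18 (PPTS, acetone/H2O) gives the epoxy acrylate aldehyde F3. Nozaki–Hiyama–Kishi closure of this more flexible epoxy ester (CrCl2, cat. NiCl2, DMSO/THF, high dilution) gives the ten-membered epoxy acrylate F4 as C1 epimers, and silylation (Et3SiCl, imidazole, CH2Cl2) gives its C1 triethylsilyl ether F5. The PMe3-mediated closure of step 11 is then run on the ring: attack of C11 on C7 of the trans-epoxide, anti to oxygen, should give the same trans-fused lactone with O8 cis to C11, the macrocyclic hydroxy lactone F6. Esterification with 22 as in step 12 gives the ester F7, and selective removal of the triethylsilyl group (PPTS, MeOH, 0 °C) gives 25.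

Step 8. What may go wrong: slow alkenyl transfer from the iodine-bearing dienylzinc to the hindered, weakly electrophilic β,β-disubstituted enal, with competing methyl transfer and weak enantiofacial control. Fallback, setting out from 12 and 7 and coming back at 16: deprotonation of 12 with LiN(SiMe3)2 (THF, −78 °C, no halogen–metal exchange) and addition of the lithium acetylide to 7 gives the racemic propargylic alcohol F8. Hydroxyl-directed trans-reduction with NaAlH2(OCH2CH2OCH3)2 (THF, −20 °C) gives the racemic E-dienol F9. Step 9 is then run as a Sharpless kinetic resolution (0.6 equiv t-BuOOH, D-(−)-diisopropyl tartrate), in which the fast-reacting 6S enantiomer gives 16.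

**Further compounds**
F1 | step 11 | diethylphosphonoacetate of 16 (ester on O6) | COC(OC)CC/C(CO[Si](C)(C)C(C)(C)C)=C\[C@@H](OC(=O)CP(=O)(OCC)OCC)[C@H]1O[C@@H]1/C=C(/C)I
F2 | step 11 | α-(diethoxyphosphoryl)-γ-lactone with free C8 hydroxyl (21 with P(O)(OEt)2 and H on C11 in place of =CH2) | CCOP(=O)(OCC)C1C(=O)O[C@H](/C=C(/CO[Si](C)(C)C(C)(C)C)CCC(OC)OC)[C@H]1[C@H](O)/C=C(/C)I
F3 | step 14 | epoxy acrylate aldehyde (18 with C1 as CHO) | O=CCC/C(CO[Si](C)(C)C(C)(C)C)=C\[C@@H](OC(=O)C=C)[C@H]1O[C@@H]1/C=C(/C)I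
F4 | step 14 | ten-membered 7,8-epoxy 6-O-acrylate with C1 hydroxyl (C1 epimer mixture) | C=CC(=O)O[C@@H]1/C=C(/CO[Si](C)(C)C(C)(C)C)CCC(O)/C(C)=C\[C@H]2O[C@H]12
F5 | step 14 | C1 triethylsilyl ether of F4 | C=CC(=O)O[C@@H]1/C=C(/CO[Si](C)(C)C(C)(C)C)CCC(O[Si](CC)(CC)CC)/C(C)=C\[C@H]2O[C@H]12
F6 | step 14 | macrocyclic α-methylene lactone with free C8 hydroxyl and C1 triethylsilyl ether | C=C1C(=O)O[C@@H]2/C=C(/CO[Si](C)(C)C(C)(C)C)CCC(O[Si](CC)(CC)CC)/C(C)=C\[C@@H](O)[C@@H]12
F7 | step 14 | C1 triethylsilyl ether of 25 | C=C1C(=O)O[C@@H]2/C=C(/CO[Si](C)(C)C(C)(C)C)CCC(O[Si](CC)(CC)CC)/C(C)=C\[C@@H](OC(=O)[C@@H](C)CC)[C@@H]12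
F8 | step 8 | racemic propargylic alcohol (C7≡C8 analogue of 15) | COC(OC)CC/C(CO[Si](C)(C)C(C)(C)C)=C\C(O)C#C/C=C(/C)I
F9 | step 8 | racemic 15 | COC(OC)CC/C(CO[Si](C)(C)C(C)(C)C)=C\C(O)/C=C/C=C(/C)I
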